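The earlier runs and the new flask stem from a simulated flask on assumed constants; the scatter is artificial.

| setting | red | ochre | flask |
|---|---|---|---|
| solid substrate | 5 mM | 20 mM | 10 mM |
| remark | run made earlier | run made earlier |  |
| time |  |  | 20 min |

| run | time / min | target / % | solid substrate / % |
|---|---|---|---|
| red | 0.833 | 10.5 | 33.1 |
| red | 1.33 | 11.6 | 6.1 |
| red | 2.50 | 13.2 | 0 |
| red | 4.00 | 9.5 | 0 |
| red | 8.00 | 2.9 | 0 |
| red | 15.0 | 3.1 | 0 |
| red | 25.0 | 0.8 | 0.6 |
| ochre | 0.833 | 0.4 | 84.0 |
| ochre | 1.33 | 2.9 | 74.7 |
| ochre | 2.50 | 4.5 | 59.2 |
| ochre | 4.00 | 7.2 | 37.1 |
| ochre | 8.00 | 6.0 | 1.5 |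
| ochre | 15.0 | 3.7 | 0.8 |
| ochre | 25.0 | 2.7 | 0 |

(readings scatter by 1 percentage point)

* time up to 20 min at which target stands highest
* the amount of target, in percent of the solid substrate charged, at that time

- solid substrate is a solid; its amount is given per volume of the solution
- the numbers in the tables scatter by 1 percentage point (one standard deviation)
- at the start none of the solid substrate is in solution

No target can come from solid substrate that has not dissolved, and at the start none of it is in solution. The readings therefore begin with the solid. The ochre run loses it steadily between its first and fourth readings: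

v = 2.96 mM min⁻¹

This v is the clearance rate, the solid substrate lost per minute as a concentration. The red run reads 2.72 mM min⁻¹ over its first two readings. The loss therefore reads as apparent zero order while solid lasts.

The bench rule follows: the charge divided by v gives the clearance time t_c, and target stands highest at t_c. For the flask:

t_c = 3.38 min

The rule has a border. The red run has t_c = 1.69 min, and its highest target reading comes later, at 2.50 min, a ratio of 1.48. The ochre run has t_c = 6.75 min, and its highest reading comes earlier, at 4.00 min, a ratio of 0.593. But these highest readings stand above their neighbours at 1.33 min and 8.00 min by 1.6 percentage points and 1.2 points, against a scatter of 1 point. Each t_c also lies between the two times of its run. So the readings do not tell either peak from t_c, and that spacing is the border of the rule. The charge of the flask lies between those of the two runs, so its peak is placed near t_c, with a height between 7.2% and 13.2%.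

The forecast gives 3.2 min and 10.3%: “Target peaks around the end of dissolution”.

The flask peaks at 3.27 min with 11.6% and then holds 0% solid substrate.

    starting material → intermediate (k = 0.0210 s⁻¹)
    intermediate ⇌ target (K = 0.730, k = 0.250 s⁻¹)
    solid substrate ⇌ starting material, rate k3*(cs3 - [starting material]) while solid is left; crystals form when [starting material] > cs3 (solubility = 3.60 mM, k = 0.0270 s⁻¹)
    target ⇌ isomer of the product B (K = 19.0, k = 0.0260 s⁻¹)
    2 starting material → self-condensation product (k = 1.80 L mol⁻¹ s⁻¹)
    intermediate ⇌ isomer of the product A (K = 3.10, k = 0.00340 s⁻¹)

Used again, v leaves 40.8% of the flask's charge as solid at 2.00 min, where the flask holds 32.9%. The neighbour charged with 40 mM has t_c = 13.5 min, shorter than 20.0 min, and at that time it holds 0% solid substrate.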